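The route cuts the benzylic CH2–aryl bond of the C3 side chain, which reduces the left half to a simple C3-methyl succinate. The free C4 carboxylic acid lies exactly β to that carbon. It can therefore steer palladium into a methyl C–H bond through a five-membered palladacycle (Pd–O–C4–C3–CH2), whereas the C1 methyl ester cannot. One carboxylate-directed β-C(sp3)–H arylation joins the complete, stereodefined (2S,3S)-2-aryl-3-methylsuccinic half-ester to a silyl-protected 4-iodo-2-prenylphenol, whose iodine sits para to oxygen on the prenylated ring. Both stereocentres are set beforehand by an oxazolidinone-controlled displacement of L-lactate triflate. Only desilylation follows the coupling.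

Key step: step 9

Remark: in the discussion C1 = ester carbonyl, C2 = CH bearing the 4-hydroxyphenyl ring (ring A), C3 = CH bearing CH3 or CH2–ring B, and C4 = acid carbon; systematic names keep their own IUPAC locants.

Step 1
Reactants: 1 4-hydroxyphenylacetic acid
Product: 3 2-[4-(triisopropylsilyloxy)phenyl]acetic acid, via bis-TIPS derivative 2 (not isolated)
Conditions: TIPSCl (2.2 equiv), imidazole, DMF, rt; then K2CO3, THF/MeOH/H2O, rt; citric acid work-up
Reagents that add atoms: chlorotriisopropylsilane CC(C)[Si](Cl)(C(C)C)C(C)C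
Why: Exhaustive silylation followed by selective hydrolysis of the much more labile silyl ester is standard protecting-group chemistry and leaves the robust aryl TIPS ether, which must survive the later enolate, Lewis-acid, hydrogenation and Pd(II) conditions.

Step 2
Reactants: 3 2-[4-(triisopropylsilyloxy)phenyl]acetic acid; 4 (4S)-4-benzyl-1,3-oxazolidin-2-one
Product: 6 (4S)-4-benzyl-3-{2-[4-(triisopropylsilyloxy)phenyl]acetyl}-1,3-oxazolidin-2-one, via mixed pivalic anhydride 5 (not isolated)
Conditions: PivCl, Et3N, THF, −20 °C; then 4, LiCl, −20 °C → rt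
Reagents that add atoms: pivaloyl chloride CC(C)(C)C(=O)Cl (its atoms stay only in intermediate 5)
Why: N-Acylation of the oxazolidinone through the mixed pivalic anhydride (Et3N/LiCl variant) takes place at the less hindered arylacetyl carbonyl and does not touch the auxiliary stereocentre.

Step 3
Reactants: 7 benzyl (2S)-2-hydroxypropanoate (benzyl L-lactate)
Product: 8 benzyl (2S)-2-(trifluoromethylsulfonyloxy)propanoate
Conditions: Tf2O, 2,6-lutidine, CH2Cl2, −78 → 0 °C; used fresh
Reagents that add atoms: triflic anhydride O=S(=O)(OS(=O)(=O)C(F)(F)F)C(F)(F)F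
Why: O-Sulfonylation breaks only the O–H bond, so the S configuration of the lactate carbon is retained and a very reactive secondary SN2 electrophile results.

Step 4
Reactants: 6 (4S)-4-benzyl-3-{2-[4-(triisopropylsilyloxy)phenyl]acetyl}-1,3-oxazolidin-2-one; 8 benzyl (2S)-2-(trifluoromethylsulfonyloxy)propanoate
Product: 10 benzyl (2S,3S)-4-[(4S)-4-benzyl-2-oxo-1,3-oxazolidin-3-yl]-2-methyl-4-oxo-3-[4-(triisopropylsilyloxy)phenyl]butanoate, via sodium (Z)-enolate 9 (not isolated)
Conditions: NaHMDS, THF, −78 °C; then 8, −78 → −20 °C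
Reagents that add atoms: sodium hexamethyldisilazide [Na+].C[Si](C)(C)[N-][Si](C)(C)C (sodium, only in intermediate 9)
Why: In this Evans asymmetric alkylation with an α-triflyloxy ester, the chelated (Z)-enolate is attacked on the face opposite the benzyl group of the auxiliary, which sets C2 as S, while SN2 inversion at the lactate carbon sets C3 (the descriptor stays S because the priorities change), giving the anti (erythro) succinate.

Step 5
Reactants: 10 benzyl (2S,3S)-4-[(4S)-4-benzyl-2-oxo-1,3-oxazolidin-3-yl]-2-methyl-4-oxo-3-[4-(triisopropylsilyloxy)phenyl]butanoate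
Product: 11 1-benzyl 4-methyl (2S,3S)-2-methyl-3-[4-(triisopropylsilyloxy)phenyl]butanedioate
Conditions: Yb(OTf)3 (10 mol %), MeOH, 45 °C
Reagents that add atoms: methanol CO
Why: In this Lewis-acid-catalysed transesterification of an N-acyloxazolidinone, Yb(III) chelates the two imide carbonyls and activates only the exocyclic one towards methanol without base, so C2 should not epimerise and the non-chelating benzyl ester should stay untouched.

Step 6
Reactants: 11 1-benzyl 4-methyl (2S,3S)-2-methyl-3-[4-(triisopropylsilyloxy)phenyl]butanedioate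
Product: 12 (2S,3S)-4-methoxy-2-methyl-4-oxo-3-[4-(triisopropylsilyloxy)phenyl]butanoic acid
Conditions: H2 (1 atm), 10 % Pd/C, EtOAc, rt
Reagents that add atoms: none
Why: Catalytic hydrogenolysis cleaves only the benzylic C–O bond of the ester and unmasks the directing C4 carboxylic acid at a stage where no alkene is present.

Step 7
Reactants: 13 4-iodophenol; 14 prenyl bromide (1-bromo-3-methylbut-2-ene)
Product: 16 4-iodo-2-(3-methylbut-2-en-1-yl)phenol, via sodium 4-iodophenoxide 15 (not isolated)
Conditions: NaH, toluene, 0 °C → rt; then 14, rt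
Reagents that add atoms: sodium hydride [Na+].[H-] (sodium, only in intermediate 15)
Why: In this ortho-C-alkylation of a phenoxide held as a tight sodium ion pair in a non-polar solvent, oxygen is shielded by the cation, the para position is blocked by iodine, and SN2 attack on the primary allylic carbon gives the linear prenyl group.

Step 8
Reactants: 16 4-iodo-2-(3-methylbut-2-en-1-yl)phenol
Product: 17 [4-iodo-2-(3-methylbut-2-en-1-yl)phenoxy]triisopropylsilane
Conditions: TIPSCl, imidazole, DMF, rt
Reagents that add atoms: chlorotriisopropylsilane CC(C)[Si](Cl)(C(C)C)C(C)C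
Why: Standard silylation masks the oxygen next to the prenyl group against Pd(II)-mediated oxidative cyclisation and silver oxidation in the coupling.

Step 9
Reactants: 12 (2S,3S)-4-methoxy-2-methyl-4-oxo-3-[4-(triisopropylsilyloxy)phenyl]butanoic acid; 17 [4-iodo-2-(3-methylbut-2-en-1-yl)phenoxy]triisopropylsilane
Product: 18 (2S,3S)-4-methoxy-2-{[3-(3-methylbut-2-en-1-yl)-4-(triisopropylsilyloxy)phenyl]methyl}-4-oxo-3-[4-(triisopropylsilyloxy)phenyl]butanoic acid
Conditions: Pd(OAc)2 (10 mol %), N-acetyl-β-alanine (20 mol %), 17 (1.5 equiv), Ag2CO3, K2HPO4, HFIP, 85 °C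
Reagents that add atoms: none
Why: The potassium carboxylate of 12 binds Pd(II) and, assisted by the N-acyl amino acid ligand, concerted metalation–deprotonation of the C3 methyl group gives a five-membered palladacycle; oxidative addition of the C–I bond of 17 to give Pd(IV) and C(sp3)–C(sp2) reductive elimination form the CH2–aryl bond, and Ag2CO3 removes iodide to regenerate Pd(II). The closest known reaction type is the ligand-enabled, native-carboxylate-directed β-C(sp3)–H arylation of α-branched aliphatic acids with aryl iodides in HFIP. No ring of the product is closed (the palladacycle is transient) and no stereocentre is created; C3 keeps its configuration because its own C–H bond is never broken, and C2 should hold because the weakly acidic HFIP/phosphate medium does not enolise the arylacetate unit. Site selectivity is secured by the substrate: the methyl group offers the only primary β-C–H bonds, the other β position (C2–H) is tertiary, the ester does not direct, the ortho C–H bonds of ring A would need a seven-membered palladacycle, and the new benzylic CH2 is far less reactive than CH3, so arylation should stop after one event. Chemoselectivity requires the prenyl group to stay a spectator, which its trisubstituted, unactivated alkene (a poor partner for carbopalladation) and the TIPS cap on the neighbouring oxygen (no Wacker-type cyclisation, no phenol oxidation by silver) should ensure.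

Step 10
Reactants: 18 (2S,3S)-4-methoxy-2-{[3-(3-methylbut-2-en-1-yl)-4-(triisopropylsilyloxy)phenyl]methyl}-4-oxo-3-[4-(triisopropylsilyloxy)phenyl]butanoic acid
Product: 19 asperteretal G2
Conditions: TBAF, AcOH (1:1), THF, 0 °C
Reagents that add atoms: none
Why: Fluoride-driven cleavage of both aryl silyl ethers, buffered by acetic acid, avoids the base that could epimerise C2 or hydrolyse the methyl ester and also the strong acid that would cyclise the ortho-prenylphenol to a chroman.

Compound list
1 | 4-hydroxyphenylacetic acid | OC(=O)Cc1ccc(O)cc1 | starting material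
2 | triisopropylsilyl 2-[4-(triisopropylsilyloxy)phenyl]acetate | CC(C)[Si](C(C)C)(C(C)C)OC(=O)Cc1ccc(O[Si](C(C)C)(C(C)C)C(C)C)cc1 | intermediate (not isolated)
3 | 2-[4-(triisopropylsilyloxy)phenyl]acetic acid | OC(=O)Cc1ccc(O[Si](C(C)C)(C(C)C)C(C)C)cc1 | intermediate
4 | (4S)-4-benzyl-1,3-oxazolidin-2-one | O=C1N[C@@H](Cc2ccccc2)CO1 | starting material
5 | 2-[4-(triisopropylsilyloxy)phenyl]acetic pivalic anhydride | CC(C)(C)C(=O)OC(=O)Cc1ccc(O[Si](C(C)C)(C(C)C)C(C)C)cc1 | intermediate (not isolated)
6 | (4S)-4-benzyl-3-{2-[4-(triisopropylsilyloxy)phenyl]acetyl}-1,3-oxazolidin-2-one | O=C(Cc1ccc(O[Si](C(C)C)(C(C)C)C(C)C)cc1)N1C(=O)OC[C@@H]1Cc1ccccc1 | intermediate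
7 | benzyl (2S)-2-hydroxypropanoate | C[C@H](O)C(=O)OCc1ccccc1 | starting material
8 | benzyl (2S)-2-(trifluoromethylsulfonyloxy)propanoate | C[C@H](OS(=O)(=O)C(F)(F)F)C(=O)OCc1ccccc1 | intermediate
9 | sodium (Z)-enolate of 6 | [Na+].[O-]/C(=C\c1ccc(O[Si](C(C)C)(C(C)C)C(C)C)cc1)N1C(=O)OC[C@@H]1Cc1ccccc1 | intermediate (not isolated)
10 | benzyl (2S,3S)-4-[(4S)-4-benzyl-2-oxo-1,3-oxazolidin-3-yl]-2-methyl-4-oxo-3-[4-(triisopropylsilyloxy)phenyl]butanoate | O=C([C@H](c1ccc(O[Si](C(C)C)(C(C)C)C(C)C)cc1)[C@H](C)C(=O)OCc1ccccc1)N1C(=O)OC[C@@H]1Cc1ccccc1 | intermediate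
11 | 1-benzyl 4-methyl (2S,3S)-2-methyl-3-[4-(triisopropylsilyloxy)phenyl]butanedioate | COC(=O)[C@H](c1ccc(O[Si](C(C)C)(C(C)C)C(C)C)cc1)[C@H](C)C(=O)OCc1ccccc1 | intermediate
12 | (2S,3S)-4-methoxy-2-methyl-4-oxo-3-[4-(triisopropylsilyloxy)phenyl]butanoic acid | COC(=O)[C@H](c1ccc(O[Si](C(C)C)(C(C)C)C(C)C)cc1)[C@H](C)C(=O)O | intermediate
13 | 4-iodophenol | Oc1ccc(I)cc1 | starting material
14 | prenyl bromide | CC(C)=CCBr | starting material
15 | sodium 4-iodophenoxide | [Na+].[O-]c1ccc(I)cc1 | intermediate (not isolated)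
16 | 4-iodo-2-(3-methylbut-2-en-1-yl)phenol | CC(C)=CCc1cc(I)ccc1O | intermediate
17 | [4-iodo-2-(3-methylbut-2-en-1-yl)phenoxy]triisopropylsilane | CC(C)=CCc1cc(I)ccc1O[Si](C(C)C)(C(C)C)C(C)C | intermediate
18 | (2S,3S)-4-methoxy-2-{[3-(3-methylbut-2-en-1-yl)-4-(triisopropylsilyloxy)phenyl]methyl}-4-oxo-3-[4-(triisopropylsilyloxy)phenyl]butanoic acid | COC(=O)[C@H](c1ccc(O[Si](C(C)C)(C(C)C)C(C)C)cc1)[C@H](Cc1ccc(O[Si](C(C)C)(C(C)C)C(C)C)c(CC=C(C)C)c1)C(=O)O | intermediate
19 | asperteretal G2, (2S,3S)-2-{[4-hydroxy-3-(3-methylbut-2-en-1-yl)phenyl]methyl}-3-(4-hydroxyphenyl)-4-methoxy-4-oxobutanoic acid | COC(=O)[C@H](c1ccc(O)cc1)[C@H](Cc1ccc(O)c(CC=C(C)C)c1)C(=O)O | target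

Total step count: 10. Longest linear sequence: 7 steps (1, 2, 4, 5, 6, 9, 10).

Steps most likely to fail

**Step 9.**
- Pd(II) and Ag(I) may engage the prenyl double bond in hot HFIP, through migration into conjugation or allylic palladation.
- The aryl silyl ethers may be lost.
- C–H cleavage next to the bulky C2 substituent may be slow.
- C2 may epimerise on prolonged heating.

The fallback sets out from 12 and returns at 18, and it introduces the prenyl group only after the C–H arylation. Commercial 2-bromo-4-iodophenol is silylated (TIPSCl, imidazole) to (2-bromo-4-iodophenoxy)triisopropylsilane F1. The same carboxylate-directed arylation of 12 reacts at C–I and tolerates C–Br, so it should give (2S,3S)-2-{[3-bromo-4-(triisopropylsilyloxy)phenyl]methyl}-4-methoxy-4-oxo-3-[4-(triisopropylsilyloxy)phenyl]butanoic acid F2. A linear-selective Suzuki–Miyaura coupling of F2 with prenylboronic acid pinacol ester (Pd/biarylphosphine, aq K3PO4, THF, 40 °C) then leads to 18.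

**Step 4.**
- Displacement at a secondary carbon by a stabilised, hindered enolate may be sluggish.
- The triflate may eliminate or racemise.
- The pairing of auxiliary and lactate may be mismatched.
- Proton exchange between product and enolate may erode C2.

The fallback sets out from 3 and returns at 12, bypassing steps 2–6.
- Acid 3 is esterified (C6F5OH, EDC) to pentafluorophenyl 2-[4-(triisopropylsilyloxy)phenyl]acetate F3.
- Crotyl alcohol and Boc2O give tert-butyl (E)-but-2-en-1-yl carbonate F4.
- A stereodivergent branched-selective allylic alkylation follows, using a cyclometalated iridium–phosphoramidite complex and benzotetramisole. The enantiomer of each catalyst is chosen independently for the required isomer. This gives pentafluorophenyl (2S,3R)-3-methyl-2-[4-(triisopropylsilyloxy)phenyl]pent-4-enoate F5.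
- F5 is methanolysed in the same flask (MeOH, DMAP) to methyl (2S,3R)-3-methyl-2-[4-(triisopropylsilyloxy)phenyl]pent-4-enoate F6.
- Ozonolysis (O3, CH2Cl2/MeOH, −78 °C; Me2S) gives methyl (2S,3S)-3-methyl-4-oxo-2-[4-(triisopropylsilyloxy)phenyl]butanoate F7.
- Pinnick oxidation of F7 delivers 12.

**Step 5.**
- Methanol may attack the endocyclic carbamate carbonyl of the hindered imide.
- The benzyl ester may slowly exchange for a methyl ester, which would erase the differentiation of the two carboxyl groups.

The fallback sets out from 10 and returns at 11. Hydroperoxide cleavage (LiOH, H2O2, THF/H2O, 0 °C) is selective for the exocyclic carbonyl. It gives (2S,3S)-4-(benzyloxy)-3-methyl-4-oxo-2-[4-(triisopropylsilyloxy)phenyl]butanoic acid F8. F8 is methylated under neutral conditions (TMSCHN2, toluene/MeOH, 0 °C) to 11.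

Further compounds
F1 | step 9 | (2-bromo-4-iodophenoxy)triisopropylsilane | CC(C)[Si](Oc1ccc(I)cc1Br)(C(C)C)C(C)C
F2 | step 9 | (2S,3S)-2-{[3-bromo-4-(triisopropylsilyloxy)phenyl]methyl}-4-methoxy-4-oxo-3-[4-(triisopropylsilyloxy)phenyl]butanoic acid | COC(=O)[C@H](c1ccc(O[Si](C(C)C)(C(C)C)C(C)C)cc1)[C@H](Cc1ccc(O[Si](C(C)C)(C(C)C)C(C)C)c(Br)c1)C(=O)O
F3 | step 4 | pentafluorophenyl 2-[4-(triisopropylsilyloxy)phenyl]acetate | CC(C)[Si](Oc1ccc(CC(=O)Oc2c(F)c(F)c(F)c(F)c2F)cc1)(C(C)C)C(C)C
F4 | step 4 | tert-butyl (E)-but-2-en-1-yl carbonate | C/C=C/COC(=O)OC(C)(C)C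
F5 | step 4 | pentafluorophenyl (2S,3R)-3-methyl-2-[4-(triisopropylsilyloxy)phenyl]pent-4-enoate | O=C(Oc1c(F)c(F)c(F)c(F)c1F)[C@H](c1ccc(O[Si](C(C)C)(C(C)C)C(C)C)cc1)[C@H](C)C=C
F6 | step 4 | methyl (2S,3R)-3-methyl-2-[4-(triisopropylsilyloxy)phenyl]pent-4-enoate | COC(=O)[C@H](c1ccc(O[Si](C(C)C)(C(C)C)C(C)C)cc1)[C@H](C)C=C
F7 | step 4 | methyl (2S,3S)-3-methyl-4-oxo-2-[4-(triisopropylsilyloxy)phenyl]butanoate | COC(=O)[C@H](c1ccc(O[Si](C(C)C)(C(C)C)C(C)C)cc1)[C@H](C)C=O
F8 | step 5 | (2S,3S)-4-(benzyloxy)-3-methyl-4-oxo-2-[4-(triisopropylsilyloxy)phenyl]butanoic acid | OC(=O)[C@H](c1ccc(O[Si](C(C)C)(C(C)C)C(C)C)cc1)[C@H](C)C(=O)OCc1ccccc1
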